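C1 (next to quaternary C8) and C5 are the prenylated bridgeheads and C9 is the bridging ketone. Ring A is C1–C2–C3–C4–C5–C9 and ring B is C1–C8–C7–C6–C5–C9. "Top" is the face of ring B that carries the C2–C4 bridge, "bottom" the other face.
Cuts, from the target backwards: C3–C(aroyl), C4–O, C4–C5 (ring A), C1–C2, the CH2–CH= bond of the C1 prenyl chain, C1=CH2, C8–homoprenyl, C5–prenyl, C8–CH3, then C1–C8 and C6–C7 of ring B.
Enabling feature: C4 is a carbonyl-level carbon bonded to quaternary C5, C5 is α to the C9 ketone of ring B, and C4 is tied to C1 through C3 and the C2 ketone. A 3-bromopropynoyl group on C1 therefore holds its bromine-bearing carbon over C5 of a C9=C5 silyl enol ether, and making C4–C5 closes ring A while bromine keeps C4 at the enol oxidation level.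
Forward order: ring B is made first (Michael addition, then aldol condensation) and is substituted at C8, C5, C8 and C1 in that order. Ring A is closed next, and the methoxy group, the aroyl group and the free enol and phenol come last.
Stereochemistry: C7 comes from an (S)-prolinol ether catalyst and C8 from copper-mediated addition anti to the C7 prenyl group. C1 is set by bringing in the acyl carbon C2 last, because electrophiles reach C1 anti to the axial C8 methyl and the C7 prenyl group. C5 follows from the geometry of the bridge.

Key step: step 13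

Remark: C5 is carried as a mixture of epimers from step 5 to step 11 and is written without a descriptor, because step 12 makes it trigonal. The carbinol carbon formed in step 9 is also left open, and the target is drawn as its C4 enol tautomer.

Step 1
Reactants: 1 2-methylbut-3-en-2-ol; 2 ethyl vinyl ether
Product: 4 5-methylhex-4-enal, via allyl vinyl ether 3 (not isolated)
Conditions: H3PO4 (cat.), excess 2, sealed vessel, 150 °C
Reagents that add atoms: none
Why: Acid-catalysed transvinylation gives the tertiary allyl vinyl ether, which undergoes an aliphatic Claisen [3,3] rearrangement at this temperature to the γ,δ-unsaturated aldehyde that already holds the future C7 prenyl group.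

Step 2
Reactants: 4 5-methylhex-4-enal; 5 but-3-en-2-one
Product: 7 (4S)-4-(3-methylbut-2-enyl)cyclohex-2-en-1-one, via keto aldehyde 6 (not isolated)
Conditions: (S)-2-[methoxy(diphenyl)methyl]pyrrolidine (5 mol %), ethyl 3,4-dihydroxybenzoate (20 mol %), neat, 4 °C; then LiOH, i-PrOH, rt
Reagents that add atoms: none
Why: This is an enamine-catalysed asymmetric Michael addition followed by intramolecular aldol condensation (Robinson-type annulation), in which the E-enamine of 4 is shielded on one face by the diphenyl(methoxy)methyl group so that 5 is attacked from the open face and C7 is set as S, after which lithium hydroxide closes ring B between the methyl ketone carbon (C1) and the aldehyde carbon (C8).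

Step 3
Reactants: 7 (4S)-4-(3-methylbut-2-enyl)cyclohex-2-en-1-one
Product: 8 {[(3S,4S)-3-methyl-4-(3-methylbut-2-enyl)cyclohex-1-en-1-yl]oxy}trimethylsilane
Conditions: MeMgBr, CuBr·SMe2 (10 mol %), TMSCl, DMPU, THF, −78 °C
Reagents that add atoms: methylmagnesium bromide, C[Mg]Br; chlorotrimethylsilane, C[Si](C)(C)Cl
Why: In this copper-catalysed, chlorosilane-accelerated conjugate addition of a Grignard reagent, methyl enters C8 anti to the C7 prenyl group (a transient centre that step 4 erases) and the enolate is caught regiospecifically as the C9=C1 silyl enol ether.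

Step 4
Reactants: 8 {[(3S,4S)-3-methyl-4-(3-methylbut-2-enyl)cyclohex-1-en-1-yl]oxy}trimethylsilane
Product: 9 (4S)-3-methyl-4-(3-methylbut-2-enyl)cyclohex-2-en-1-one
Conditions: Pd(OAc)2 (10 mol %), O2 (1 atm), DMSO, rt
Reagents that add atoms: none
Why: In this Saegusa–Ito oxidation in its oxygen-coupled catalytic form, the oxa-π-allyl complex of divalent palladium formed from the regiodefined enol ether undergoes β-hydride elimination from C8 and returns the enone with the C8 methyl group in place, while the trisubstituted prenyl alkene stays inert.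

Step 5
Reactants: 9 (4S)-3-methyl-4-(3-methylbut-2-enyl)cyclohex-2-en-1-one; 10 1-bromo-3-methylbut-2-ene
Product: 12 (4R)-3-methyl-4,6-bis(3-methylbut-2-enyl)cyclohex-2-en-1-one (C5 epimers; same spatial arrangement at C7 as in 9), via lithium dienolate 11 (not isolated)
Conditions: LDA, THF, −78 °C; then 10, −78 → 0 °C
Reagents that add atoms: none
Why: Kinetic deprotonation of a 3-methylcyclohexenone by a lithium amide occurs at the α′ carbon (C5) to give the cross-conjugated dienolate, whose SN2 alkylation with the allylic bromide installs the C5 prenyl group before any base-sensitive group is present.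

Step 6
Reactants: 12 (4R)-3-methyl-4,6-bis(3-methylbut-2-enyl)cyclohex-2-en-1-one; 13 5-bromo-2-methylpent-2-ene
Product: 15 C9=C1 trimethylsilyl enol ether of ring B with C8 methyl (bottom) plus 4-methylpent-3-enyl (top) and C7 prenyl (bottom) and C5 prenyl, via homoprenylmagnesium bromide 14 (not isolated)
Conditions: 13, Mg, THF, reflux; then CuBr·SMe2 (20 mol %), TMSCl, DMPU, 12, THF, −78 → −30 °C
Reagents that add atoms: chlorotrimethylsilane, C[Si](C)(C)Cl
Why: In this copper-catalysed conjugate addition of a Grignard reagent under chlorosilane acceleration, the nucleophile adds axially to C8 anti to the adjacent C7 prenyl group, as is the rule for 4-substituted 3-methylcyclohexenones, which puts homoprenyl on top and methyl on the bottom.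

Step 7
Reactants: 15 C9=C1 trimethylsilyl enol ether of ring B
Product: 19 ring B ketone with an exocyclic methylene group on C1, via lithium enolate 16 (not isolated), via Mannich base 17 (not isolated), via methiodide 18 (not isolated)
Conditions: MeLi, THF, 0 °C; CH2=NMe2 I, −78 °C → rt; MeI, rt; DBU, rt
Reagents that add atoms: dimethyl(methylidene)ammonium iodide (Eschenmoser's salt), C=[N+](C)C.[I-]
Why: Regiospecific release of the lithium enolate from the silyl enol ether, Mannich reaction with Eschenmoser's salt, quaternisation and E1cB loss of trimethylamine make up the standard α-methylenation of ketones, and the small iminium ion tolerates the neighbouring quaternary C8.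

Step 8
Reactants: 19 ring B ketone with an exocyclic methylene group on C1; 20 2-methylprop-1-enylmagnesium bromide
Product: 21 tetrasubstituted C9=C1 trimethylsilyl enol ether of ring B carrying the C1 prenyl group
Conditions: 20, CuBr·SMe2 (20 mol %), TMSCl, THF, −78 °C
Reagents that add atoms: chlorotrimethylsilane, C[Si](C)(C)Cl
Why: Copper-catalysed 1,4-addition of an alkenyl Grignard reagent to the unhindered exocyclic terminus of the s-cis enone completes the C1 prenyl chain and at the same time delivers regiospecifically the tetrasubstituted C9=C1 enol ether that no deprotonation could give.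

Step 9
Reactants: 21 tetrasubstituted C9=C1 trimethylsilyl enol ether of ring B; 22 3-(trimethylsilyl)prop-2-ynal
Product: 23 ring B β-hydroxy ketone carrying on C1 the prenyl group (bottom) and a 1-hydroxy-3-(trimethylsilyl)prop-2-ynyl group (top)
Conditions: BF3·OEt2, CH2Cl2, −78 °C; then H2O
Reagents that add atoms: none
Why: In this Mukaiyama aldol addition the slender, highly electrophilic ynal activated by BF3 is attacked by C1 along the axial trajectory on the top face, anti to the axial C8 methyl and the C7 prenyl group, so that C2 ends on top and the C1 prenyl group on the bottom, and loss of the silyl group makes the addition irreversible.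

Step 10
Reactants: 23 ring B β-hydroxy ketone
Product: 24 ring B ketone carrying on C1 the prenyl group (bottom) and a 3-(trimethylsilyl)propynoyl group (top)
Conditions: Dess–Martin periodinane, CH2Cl2, 0 °C → rt
Reagents that add atoms: none
Why: Dess–Martin oxidation of a secondary propargylic alcohol runs under near-neutral conditions, which avoids retro-aldol cleavage and spares the alkenes, and the 1,3-diketone formed cannot enolise at quaternary C1.

Step 11
Reactants: 24 ring B ketone with the C1 3-(trimethylsilyl)propynoyl group
Product: 25 ring B ketone carrying on C1 the prenyl group (bottom) and a 3-bromopropynoyl group (top)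
Conditions: NBS, AgNO3 (15 mol %), acetone, rt, dark
Reagents that add atoms: N-bromosuccinimide, O=C1CCC(=O)N1Br
Why: Silver-catalysed bromodesilylation of an alkynylsilane proceeds through a silver acetylide and is much faster in dry acetone than bromination of trisubstituted alkenes, a selectivity familiar from prenyl-bearing enynes.

Step 12
Reactants: 25 ring B ketone with the C1 3-bromopropynoyl group
Product: 26 C9=C5 triisopropylsilyl enol ether of ring B with the 3-bromopropynoyl group (top) and prenyl (bottom) on C1
Conditions: TIPSOTf, i-Pr2NEt, CH2Cl2, 0 °C → rt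
Reagents that add atoms: triisopropylsilyl trifluoromethanesulfonate, CC(C)[Si](OS(=O)(=O)C(F)(F)F)(C(C)C)C(C)C
Why: In this soft enolisation the silyl triflate activates the C9 carbonyl and the amine removes the only α-hydrogen left (C5–H), which merges the C5 epimers into one enol ether, while the hindered base is too bulky to add to the bromo-ynone.

Step 13
Reactants: 26 C9=C5 triisopropylsilyl enol ether of ring B with the C1 3-bromopropynoyl group
Product: 27 4-bromo-8-methyl-1,5,7-tris(3-methylbut-2-enyl)-8-(4-methylpent-3-enyl)bicyclo[3.3.1]non-3-ene-2,9-dione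
Conditions: [(t-Bu)2(2-biphenylyl)P]Au(NCMe) SbF6 (5 mol %), reagent-grade acetone, rt
Reagents that add atoms: none
Why: The cationic complex of monovalent gold binds the bromoalkyne, C5 of the enol ether attacks the bromine-bearing carbon C4 anti to gold, the silyloxocarbenium ion gives its silyl group to adventitious water, and protodeauration at C3 frees the catalyst and leaves the β-bromo enone. The closest known reaction type is the gold-catalysed carbocyclisation of cyclic silyl enol ethers onto tethered alkynes and 1-haloalkynes, which gives bicyclo[3.3.1]nonenones. Ring A closes in the 6-endo-dig mode. The new quaternary centre C5 is controlled by C1, because the three-atom bridge can span C1 and C5 only with the ynone axial on the top face, so C4 reaches C5 from the top alone. The step needs 6-endo rather than 5-exo attack, which is secured by the polarisation of the ynone (C4 is the β-carbon of the C2 ketone and bears the halogen). It also needs activation of the alkyne beside four trisubstituted alkenes, which is secured by the much higher nucleophilicity and the proximity of the enol ether and by the reluctance of an electron-poor ynone to enter enyne cycloisomerisation.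

Step 14
Reactants: 27 4-bromobicyclo[3.3.1]non-3-ene-2,9-dione
Product: 28 4-methoxy-8-methyl-1,5,7-tris(3-methylbut-2-enyl)-8-(4-methylpent-3-enyl)bicyclo[3.3.1]non-3-ene-2,9-dione
Conditions: NaOMe, MeOH, 0 °C → rt
Reagents that add atoms: sodium methoxide, [Na+].[O-]C
Why: In this addition–elimination (vinylogous acyl substitution) at the β-carbon of a β-bromo enone, methoxide adds to C4 and bromide leaves, giving the vinylogous methyl ester that masks the C2–C4 diketone.

Step 15
Reactants: 29 3-hydroxybenzoic acid
Product: 30 tert-butyldimethylsilyl 3-(tert-butyldimethylsilyloxy)benzoate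
Conditions: TBSCl (2.2 equiv), imidazole, DMF, rt
Reagents that add atoms: tert-butyldimethylsilyl chloride, CC(C)(C)[Si](C)(C)Cl
Why: Imidazole-promoted silylation converts both the phenol and the acid, which shields the phenol from the organolithium of step 17.

Step 16
Reactants: 30 tert-butyldimethylsilyl 3-(tert-butyldimethylsilyloxy)benzoate
Product: 31 3-(tert-butyldimethylsilyloxy)benzoyl chloride
Conditions: (COCl)2, DMF (cat.), CH2Cl2, 0 °C → rt
Reagents that add atoms: oxalyl chloride, O=C(Cl)C(=O)Cl
Why: Silyl esters react with the Vilsmeier-type chloroiminium salt from oxalyl chloride and dimethylformamide to give acid chlorides under neutral conditions, so the aryl silyl ether survives.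

Step 17
Reactants: 28 4-methoxybicyclo[3.3.1]non-3-ene-2,9-dione; 31 3-(tert-butyldimethylsilyloxy)benzoyl chloride
Product: 33 3-[3-(tert-butyldimethylsilyloxy)benzoyl] derivative of 28, via C3 vinyl-lithium 32 (not isolated)
Conditions: LiTMP, THF, −78 °C; then 31, −78 → −20 °C
Reagents that add atoms: none
Why: In this vinylic α-lithiation of a β-methoxy enone followed by acylation, C3–H is the only acidic hydrogen because both bridgeheads are quaternary, the hindered amide removes it, and the crowded aryl ketone formed resists a second addition.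

Step 18
Reactants: 33 3-aroyl-4-methoxybicyclo[3.3.1]non-3-ene-2,9-dione
Product: 34 (1S,5S,7R,8S)-4-hydroxy-3-(3-hydroxybenzoyl)-8-methyl-1,5,7-tris(3-methylbut-2-enyl)-8-(4-methylpent-3-enyl)bicyclo[3.3.1]non-3-ene-2,9-dione (CNP0406274.2)
Conditions: LiOH, 1,4-dioxane/H2O, 90 °C; then 1 M HCl, 0 °C
Reagents that add atoms: lithium hydroxide, [Li+].[OH-]
Why: Hydroxide adds to C4 of the vinylogous ester and expels methoxide (saponification of a vinylogous ester) and the same reagent cleaves the aryl silyl ether at silicon, so a cold, brief acidification frees the enolised triketone and the phenol in one operation.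

Compound list
1 | 2-methylbut-3-en-2-ol | CC(C)(O)C=C | starting material
2 | ethyl vinyl ether | C=COCC | starting material
3 | 3-(ethenyloxy)-3-methylbut-1-ene | C=COC(C)(C)C=C | intermediate
4 | 5-methylhex-4-enal | CC(C)=CCCC=O | intermediate
5 | but-3-en-2-one | CC(=O)C=C | starting material
6 | (2S)-5-methyl-2-(3-oxobutyl)hex-4-enal | O=C[C@H](CC=C(C)C)CCC(C)=O | intermediate
7 | (4S)-4-(3-methylbut-2-enyl)cyclohex-2-en-1-one | O=C1C=C[C@H](CC=C(C)C)CC1 | intermediate
8 | {[(3S,4S)-3-methyl-4-(3-methylbut-2-enyl)cyclohex-1-en-1-yl]oxy}trimethylsilane (methyl trans to prenyl) | C[C@H]1[C@H](CC=C(C)C)CCC(O[Si](C)(C)C)=C1 | intermediate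
9 | (4S)-3-methyl-4-(3-methylbut-2-enyl)cyclohex-2-en-1-one | O=C1C=C(C)[C@H](CC=C(C)C)CC1 | intermediate
10 | 1-bromo-3-methylbut-2-ene | CC(C)=CCBr | starting material
11 | lithium cross-conjugated dienolate of 9 | [Li]OC1=CC[C@@H](CC=C(C)C)C(C)=C1 | intermediate
12 | (4R)-3-methyl-4,6-bis(3-methylbut-2-enyl)cyclohex-2-en-1-one, C5 epimers | O=C1C=C(C)[C@H](CC=C(C)C)CC1CC=C(C)C | intermediate
13 | 5-bromo-2-methylpent-2-ene | CC(C)=CCCBr | starting material
14 | (4-methylpent-3-enyl)magnesium bromide | CC(C)=CCC[Mg]Br | intermediate
15 | C9=C1 trimethylsilyl enol ether of ring B; C8 methyl bottom, C8 homoprenyl top, C7 prenyl bottom, C5 prenyl | CC(C)=CCC[C@@]1(C)[C@H](CC=C(C)C)CC(CC=C(C)C)C(O[Si](C)(C)C)=C1 | intermediate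
16 | lithium C9=C1 enolate from 15 | CC(C)=CCC[C@@]1(C)[C@H](CC=C(C)C)CC(CC=C(C)C)C(O[Li])=C1 | intermediate
17 | C1 (dimethylamino)methyl ketone (Mannich base) | CC(C)=CCC[C@@]1(C)[C@H](CC=C(C)C)CC(CC=C(C)C)C(=O)C1CN(C)C | intermediate
18 | methiodide of 17 | CC(C)=CCC[C@@]1(C)[C@H](CC=C(C)C)CC(CC=C(C)C)C(=O)C1C[N+](C)(C)C.[I-] | intermediate
19 | ring B ketone with exocyclic C1 methylene | CC(C)=CCC[C@@]1(C)[C@H](CC=C(C)C)CC(CC=C(C)C)C(=O)C1=C | intermediate
20 | 2-methylprop-1-enylmagnesium bromide | CC(C)=C[Mg]Br | starting material
21 | tetrasubstituted C9=C1 trimethylsilyl enol ether with C1 prenyl | CC(C)=CCC[C@@]1(C)[C@H](CC=C(C)C)CC(CC=C(C)C)C(O[Si](C)(C)C)=C1CC=C(C)C | intermediate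
22 | 3-(trimethylsilyl)prop-2-ynal | C[Si](C)(C)C#CC=O | starting material
23 | ring B ketone, C1 prenyl bottom, C1 1-hydroxy-3-(trimethylsilyl)prop-2-ynyl top | CC(C)=CCC[C@@]1(C)[C@H](CC=C(C)C)CC(CC=C(C)C)C(=O)[C@@]1(CC=C(C)C)C(O)C#C[Si](C)(C)C | intermediate
24 | ring B ketone, C1 prenyl bottom, C1 3-(trimethylsilyl)propynoyl top | CC(C)=CCC[C@@]1(C)[C@H](CC=C(C)C)CC(CC=C(C)C)C(=O)[C@@]1(CC=C(C)C)C(=O)C#C[Si](C)(C)C | intermediate
25 | ring B ketone, C1 prenyl bottom, C1 3-bromopropynoyl top | CC(C)=CCC[C@@]1(C)[C@H](CC=C(C)C)CC(CC=C(C)C)C(=O)[C@@]1(CC=C(C)C)C(=O)C#CBr | intermediate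
26 | C9=C5 triisopropylsilyl enol ether of 25 | CC(C)=CCC[C@@]1(C)[C@H](CC=C(C)C)CC(CC=C(C)C)=C(O[Si](C(C)C)(C(C)C)C(C)C)[C@@]1(CC=C(C)C)C(=O)C#CBr | intermediate
27 | 4-bromo-8-methyl-1,5,7-tris(3-methylbut-2-enyl)-8-(4-methylpent-3-enyl)bicyclo[3.3.1]non-3-ene-2,9-dione | CC(C)=CCC[C@@]1(C)[C@H](CC=C(C)C)C[C@]2(CC=C(C)C)C(=O)[C@@]1(CC=C(C)C)C(=O)C=C2Br | intermediate
28 | 4-methoxy analogue of 27 | CC(C)=CCC[C@@]1(C)[C@H](CC=C(C)C)C[C@]2(CC=C(C)C)C(=O)[C@@]1(CC=C(C)C)C(=O)C=C2OC | intermediate
29 | 3-hydroxybenzoic acid | OC(=O)c1cccc(O)c1 | starting material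
30 | tert-butyldimethylsilyl 3-(tert-butyldimethylsilyloxy)benzoate | CC(C)(C)[Si](C)(C)OC(=O)c1cccc(O[Si](C)(C)C(C)(C)C)c1 | intermediate
31 | 3-(tert-butyldimethylsilyloxy)benzoyl chloride | O=C(Cl)c1cccc(O[Si](C)(C)C(C)(C)C)c1 | intermediate
32 | C3 vinyl-lithium derived from 28 | CC(C)=CCC[C@@]1(C)[C@H](CC=C(C)C)C[C@]2(CC=C(C)C)C(=O)[C@@]1(CC=C(C)C)C(=O)C([Li])=C2OC | intermediate
33 | 3-[3-(tert-butyldimethylsilyloxy)benzoyl]-4-methoxy compound | CC(C)=CCC[C@@]1(C)[C@H](CC=C(C)C)C[C@]2(CC=C(C)C)C(=O)[C@@]1(CC=C(C)C)C(=O)C(C(=O)c1cccc(O[Si](C)(C)C(C)(C)C)c1)=C2OC | intermediate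
34 | CNP0406274.2, (1S,5S,7R,8S) | CC(C)=CCC[C@@]1(C)[C@H](CC=C(C)C)C[C@]2(CC=C(C)C)C(=O)[C@@]1(CC=C(C)C)C(=O)C(C(=O)c1cccc(O)c1)=C2O | target

Total step count: 18. Longest linear sequence: 16 (steps 1–14, 17 and 18).

Steps most likely to fail

Step 9. This step joins a tetrasubstituted enol ether carbon to an aldehyde right beside quaternary C8. The addition may be so slow that hydrolysis of the enol ether or erosion of facial selectivity takes over. The fallback sets out from 21, uses the smallest carbon electrophile and builds the three-carbon unit in stages. Methyllithium in THF releases the lithium enolate F1. Monomeric formaldehyde at −78 °C should give, by the same top-face approach, the C1 hydroxymethyl ketone F2. Dess–Martin oxidation gives the keto aldehyde F3. Lithium (trimethylsilyl)acetylide at −78 °C then adds to the aldehyde, which is far more reactive than the hindered C9 ketone, and the route is rejoined at 23.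

Step 13. The catalyst may be diverted by the alkenes, the enol ether may lose its silyl group before the carbon–carbon bond forms, or the closure may drift to the 5-exo mode. The fallback sets out from 26 and replaces π-activation of the alkyne by σ-activation of the carbonyl group. TiCl4 in CH2Cl2 at −78 °C binds the C2 oxygen, and C5 adds to C4 in an intramolecular Mukaiyama–Michael reaction. Aqueous work-up rejoins the route at 27. This path makes no further compound (none F0).

Step 12. Enolisation of the hindered C9 ketone may be slow, and amine attack on the bromo-ynone may consume the substrate. The fallback sets out from 25 and gives up the silyl enol ether. KHMDS in THF at −78 °C gives the potassium enolate F4, which adds through C5 to C4 in an anionic 6-endo-dig Michael closure. Protonation rejoins the route at 27.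

Further compounds
F1 | step 9 | lithium C9=C1 enolate of the C1-prenylated ring B ketone | CC(C)=CCC[C@@]1(C)[C@H](CC=C(C)C)CC(CC=C(C)C)C(O[Li])=C1CC=C(C)C
F2 | step 9 | ring B ketone, C1 prenyl bottom, C1 hydroxymethyl top | CC(C)=CCC[C@@]1(C)[C@H](CC=C(C)C)CC(CC=C(C)C)C(=O)[C@@]1(CC=C(C)C)CO
F3 | step 9 | ring B ketone, C1 prenyl bottom, C1 formyl top | CC(C)=CCC[C@@]1(C)[C@H](CC=C(C)C)CC(CC=C(C)C)C(=O)[C@@]1(CC=C(C)C)C=O
F0 | step 13 | none | none
F4 | step 12 | potassium C9=C5 enolate of 25 | CC(C)=CCC[C@@]1(C)[C@H](CC=C(C)C)CC(CC=C(C)C)=C(O[K])[C@@]1(CC=C(C)C)C(=O)C#CBr
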